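## Retrosynthetic overview
1. The γ-lactone is formed last. One TEMPO/PhI(OAc)2 oxidation of tetraol 25 closes the lactone (C12 onto O6) and makes the C14 enal.
2. The ten-membered carbocycle is formed before the lactone, by ring-closing metathesis at C4=C5. The C1–C2 bond is made just before that by Nozaki–Hiyama–Kishi coupling of vinyl iodide 18 with the C5 aldehyde 22.
3. C5–C6 comes from vinyl Grignard addition to the β-acyloxy aldehyde 16.
4. Key step: a cationic 1,2-alkenyl shift (C11 moves from C6 to C7) on a Sharpless epoxide. It forms C7–C11, sets C7, unveils the C6 aldehyde and puts the isovalerate on O8.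
5. The C1=C10 geometry is fixed in step 1 by syn borylative allylation of a propargyl ether.

Assumption: germacrane locants (C1–C15) are used throughout, and the silyl ethers 1 and 9 are bought as such.

## Route

Step 1
Reactants: 1 tert-butyldimethyl(prop-2-yn-1-yloxy)silane; 2 allyl methyl carbonate
Product: 3 tert-butyldimethyl{[(2E)-2-[(4,4,5,5-tetramethyl-1,3,2-dioxaborolan-2-yl)methylidene]pent-4-en-1-yl]oxy}silane (boron cis to the allyl group)
Conditions: B2pin2, CuCl (5 mol %), PCy3 (6 mol %), Pd(dppf)Cl2 (2 mol %), KOtBu (10 mol %), THF, 25 °C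
Reagents that add atoms: bis(pinacolato)diboron, CC1(C)OB(OC1(C)C)B1OC(C)(C)C(C)(C)O1
Why: Three-component borylative allylation, in which syn-borylcupration puts boron on the terminal carbon and the alkenylcopper takes the allyl group from a π-allylpalladium with retention, so C9 and the future C2 position end up cis.

Step 2
Reactants: 3 alkenyl boronate
Product: 4 tert-butyl{[(2E)-2-(iodomethylidene)pent-4-en-1-yl]oxy}dimethylsilane (iodine cis to the allyl group)
Conditions: NaOH (aq), I2, THF, 0 °C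
Reagents that add atoms: iodine, II
Why: Ipso-iododeboronation of the hydroxyboronate goes with retention of the double-bond geometry.

Step 3
Reactants: 4 vinyl iodide; 5 (Z)-but-2-ene-1,4-diol
Product: 6 (2E,5E)-5-{[(tert-butyldimethylsilyl)oxy]methyl}-6-iodohexa-2,5-dien-1-ol
Conditions: second-generation Hoveyda–Grubbs catalyst (3 mol %), 5 (3 equiv), CH2Cl2, 40 °C
Reagents that add atoms: none
Why: Olefin cross-metathesis touches only the terminal alkene (the trisubstituted iodoalkene is inert) and gives the E allylic alcohol under thermodynamic control.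

Step 4
Reactants: 6 dienol
Product: 7 [(2R,3R)-3-[(2E)-2-{[(tert-butyldimethylsilyl)oxy]methyl}-3-iodoprop-2-en-1-yl]oxiran-2-yl]methanol
Conditions: Ti(OiPr)4 (10 mol %), D-(−)-diethyl tartrate (12 mol %), t-BuOOH, 4 Å sieves, CH2Cl2, −20 °C
Reagents that add atoms: tert-butyl hydroperoxide, CC(C)(C)OO
Why: Sharpless asymmetric epoxidation reacts only at the allylic-alcohol alkene, and the D-(−)-tartrate gives the (2R,3R) epoxide, which fixes C8 (final R) and the C7–O bond that is inverted in step 7.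

Step 5
Reactants: 7 epoxy alcohol
Product: 8 (2S,3R)-3-[(2E)-2-{[(tert-butyldimethylsilyl)oxy]methyl}-3-iodoprop-2-en-1-yl]oxirane-2-carbaldehyde
Conditions: TEMPO (10 mol %), PhI(OAc)2, CH2Cl2, 23 °C
Reagents that add atoms: none
Why: Oxoammonium oxidation of the primary alcohol stops at the aldehyde and leaves epoxide, silyl ether and vinyl iodide untouched.

Step 6
Reactants: 8 epoxy aldehyde; 9 [(2-bromoprop-2-en-1-yl)oxy](tert-butyl)dimethylsilane
Product: 13 2-{[(tert-butyldimethylsilyl)oxy]methyl}-1-[(2S,3R)-3-[(2E)-2-{[(tert-butyldimethylsilyl)oxy]methyl}-3-iodoprop-2-en-1-yl]oxiran-2-yl]prop-2-en-1-yl triethylsilyl ether (both C6 epimers), via alkenyllithium 10 (not isolated), via alkenylmagnesium bromide 11 (not isolated), via bromomagnesium alkoxide 12 (not isolated)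
Conditions: 9, t-BuLi (2 equiv), Et2O, −78 °C; MgBr2·OEt2; 8, −78 °C; Et3SiCl, imidazole (cat.), −78 to 0 °C
Reagents that add atoms: chlorotriethylsilane, CC[Si](Cl)(CC)CC
Why: Halogen–lithium exchange, transmetalation to magnesium (which avoids exchange with the vinyl iodide) and Grignard 1,2-addition attach C11, and the C6 epimer ratio does not matter because C6 becomes a carbonyl carbon in step 7.

Step 7
Reactants: 13 epoxy silyl ether; 14 3-methylbutanoyl chloride
Product: 16 (2R,3R,5E)-5-{[(tert-butyldimethylsilyl)oxy]methyl}-2-(3-[(tert-butyldimethylsilyl)oxy]prop-1-en-2-yl)-6-iodo-1-oxohex-5-en-3-yl 3-methylbutanoate (7R,8R), via isovaleryl triflate 15 (not isolated)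
Conditions: 14, AgOTf, 2,6-di-tert-butyl-4-methylpyridine, CH2Cl2, −78 °C, 15 min; then slow addition of 13, −78 °C
Reagents that add atoms: none
Why: Proposed new method: the acyl triflate O-acylates the strained, most basic oxygen (the epoxide) to an acyloxiranium ion; the C7–O bond then breaks while the alkenyl group on the neighbouring silyloxy carbon migrates antiperiplanar to it (a bridged cation, so alkenyl wins over hydride), giving inversion at C7 and retention at C8, and the silyl oxocarbenium ion gives Et3Si+ to triflate, so that one cationic 1,2-shift delivers the C7–C11 bond, the 7R centre, the C6 aldehyde and the O8 isovalerate; the closest known reactions are the Lewis-acid semipinacol rearrangement of 2,3-epoxy silyl ethers and the opening of epoxides by acyl halides.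

Step 8
Reactants: 16 β-acyloxy aldehyde; 17 vinylmagnesium bromide
Product: 18 (3R,4S,5R,7E)-7-{[(tert-butyldimethylsilyl)oxy]methyl}-4-(3-[(tert-butyldimethylsilyl)oxy]prop-1-en-2-yl)-3-hydroxy-8-iodoocta-1,7-dien-5-yl 3-methylbutanoate (6R,7S,8R; the C7 letter changes only through CIP ranking)
Conditions: 17 (1.2 equiv), THF, −78 °C; aq NH4Cl at −78 °C
Reagents that add atoms: none
Why: In this Grignard addition the Felkin–Anh preference (new OH syn to the alkenyl group) and the polar 1,3-anti preference of the β-acyloxy group reinforce each other in the anti aldehyde, which sets 6R.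

Step 9
Reactants: 19 2-methylprop-2-en-1-yl acetate; 20 formaldehyde (as paraformaldehyde)
Product: 21 2-(2-hydroxyethyl)prop-2-en-1-yl acetate
Conditions: (CH2O)n, Me2AlCl (2.2 equiv), CH2Cl2, −78 to 0 °C
Reagents that add atoms: none
Why: In this Lewis-acid-promoted carbonyl-ene reaction the 1,1-disubstituted alkene attacks formaldehyde and the methyl hydrogen is transferred, which keeps the allylic acetate and a new 1,1-disubstituted alkene.

Step 10
Reactants: 21 homoallylic alcohol
Product: 22 2-(2-oxoethyl)prop-2-en-1-yl acetate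
Conditions: Dess–Martin periodinane, CH2Cl2, 0 °C, used at once
Reagents that add atoms: none
Why: Dess–Martin oxidation under neutral conditions gives the β,γ-unsaturated aldehyde without moving the double bond into conjugation.

Step 11
Reactants: 18 vinyl iodide; 22 aldehyde
Product: 23 open-chain tetraene (2S,6R,7S,8R): C1–C2 joined, OH at C2 and C6, CH2=C4(CH2OAc), C5 vinyl, O8 isovalerate, TBS ethers at C12 and C14, C9 cis to C2 on C1=C10
Conditions: CrCl2 (4 equiv), chiral oxazoline–sulfonamide ligand (antipode for Re-face attack), Et3N, NiCl2 (5 mol %), THF, 25 °C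
Reagents that add atoms: none
Why: Nozaki–Hiyama–Kishi coupling keeps the iodoalkene geometry and tolerates esters and the free OH, and the chiral complex of trivalent chromium sends the alkenyl group to the Re face of 22, which sets 2S.

Step 12
Reactants: 23 tetraene
Product: 24 ten-membered carbocycle (2S,6R,7S,8R; both ring double bonds ring-cis, E by CIP) bearing 2-OH, 6-OH, 15-OAc, 8-O-isovalerate, 14-OTBS and the 3-(TBSO)prop-1-en-2-yl group at C7
Conditions: second-generation Hoveyda–Grubbs catalyst (15 mol %), 1,4-benzoquinone (30 mol %), toluene (0.5 mM), 80 °C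
Reagents that add atoms: none
Why: Ring-closing metathesis starts at the C5 vinyl group, whose only productive partner is CH2=C4, and the ring-cis alkene (C3 cis to C6) is the less strained isomer in a ten-membered ring that already holds one cis double bond.

Step 13
Reactants: 24 bis-silyl ether
Product: 25 tetraol (2S,6R,7S,8R) with free OH at C2, C6, C12 and C14
Conditions: HF·pyridine, pyridine, THF, 0 to 23 °C
Reagents that add atoms: none
Why: Fluoride desilylation under mildly acidic conditions removes both primary TBS groups without acyl migration of the acetate or the isovalerate.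

Step 14
Reactants: 25 tetraol
Product: 27 target CNP0524123.1 (2S,6R,7R,8R), via lactol 26 (not isolated)
Conditions: TEMPO (20 mol %), PhI(OAc)2 (3.3 equiv), CH2Cl2, 23 °C
Reagents that add atoms: none
Why: TEMPO/PhI(OAc)2 oxidation takes the two primary allylic alcohols much faster than the secondary C2 alcohol, so C14 gives the enal while the C12 aldehyde is trapped by O6 as a lactol and oxidised on to the trans-fused α-methylene-γ-lactone.

## Compound list
1 | tert-butyldimethyl(prop-2-yn-1-yloxy)silane | C#CCO[Si](C)(C)C(C)(C)C | starting material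
2 | allyl methyl carbonate | C=CCOC(=O)OC | starting material
3 | (E)-alkenyl pinacol boronate, B cis to allyl | C=CC/C(CO[Si](C)(C)C(C)(C)C)=C\B1OC(C)(C)C(C)(C)O1 | intermediate
4 | (E)-vinyl iodide, I cis to allyl | C=CC/C(CO[Si](C)(C)C(C)(C)C)=C\I | intermediate
5 | (Z)-but-2-ene-1,4-diol | OC/C=C\CO | starting material
6 | (2E,5E)-iododienol | OC/C=C/C/C(CO[Si](C)(C)C(C)(C)C)=C\I | intermediate
7 | (2R,3R)-epoxy alcohol | OC[C@H]1O[C@@H]1C/C(CO[Si](C)(C)C(C)(C)C)=C\I | intermediate
8 | (2S,3R)-epoxy aldehyde | O=C[C@H]1O[C@@H]1C/C(CO[Si](C)(C)C(C)(C)C)=C\I | intermediate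
9 | [(2-bromoprop-2-en-1-yl)oxy](tert-butyl)dimethylsilane | C=C(Br)CO[Si](C)(C)C(C)(C)C | starting material
10 | 3-[(tert-butyldimethylsilyl)oxy]prop-1-en-2-yllithium | [Li]C(=C)CO[Si](C)(C)C(C)(C)C | intermediate
11 | bromo{3-[(tert-butyldimethylsilyl)oxy]prop-1-en-2-yl}magnesium | Br[Mg]C(=C)CO[Si](C)(C)C(C)(C)C | intermediate
12 | bromomagnesium alkoxide of the C6 carbinol (both epimers) | C=C(CO[Si](C)(C)C(C)(C)C)C(O[Mg]Br)[C@H]1O[C@@H]1C/C(CO[Si](C)(C)C(C)(C)C)=C\I | intermediate
13 | epoxy triethylsilyl ether (both C6 epimers) | C=C(CO[Si](C)(C)C(C)(C)C)C(O[Si](CC)(CC)CC)[C@H]1O[C@@H]1C/C(CO[Si](C)(C)C(C)(C)C)=C\I | intermediate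
14 | 3-methylbutanoyl chloride | CC(C)CC(=O)Cl | starting material
15 | 3-methylbutanoyl trifluoromethanesulfonate | CC(C)CC(=O)OS(=O)(=O)C(F)(F)F | intermediate
16 | (7R,8R)-β-isovaleryloxy aldehyde | O=C[C@H](C(=C)CO[Si](C)(C)C(C)(C)C)[C@H](OC(=O)CC(C)C)C/C(CO[Si](C)(C)C(C)(C)C)=C\I | intermediate
17 | vinylmagnesium bromide | C=C[Mg]Br | starting material
18 | (6R,7S,8R)-vinyl carbinol | C=C[C@@H](O)[C@H](C(=C)CO[Si](C)(C)C(C)(C)C)[C@H](OC(=O)CC(C)C)C/C(CO[Si](C)(C)C(C)(C)C)=C\I | intermediate
19 | 2-methylprop-2-en-1-yl acetate | C=C(C)COC(C)=O | starting material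
20 | formaldehyde | C=O | starting material
21 | 2-(2-hydroxyethyl)prop-2-en-1-yl acetate | C=C(CCO)COC(C)=O | intermediate
22 | 2-(2-oxoethyl)prop-2-en-1-yl acetate | C=C(CC=O)COC(C)=O | intermediate
23 | (2S,6R,7S,8R)-open-chain tetraene | C=C(COC(C)=O)C[C@H](O)/C=C(/CO[Si](C)(C)C(C)(C)C)C[C@@H](OC(=O)CC(C)C)[C@@H](C(=C)CO[Si](C)(C)C(C)(C)C)[C@H](O)C=C | intermediate
24 | (2S,6R,7S,8R)-cyclodecadiene bis-TBS ether | O[C@@H]1/C=C(/COC(C)=O)C[C@H](O)/C=C(/CO[Si](C)(C)C(C)(C)C)C[C@@H](OC(=O)CC(C)C)[C@H]1C(=C)CO[Si](C)(C)C(C)(C)C | intermediate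
25 | (2S,6R,7S,8R)-tetraol | O[C@@H]1/C=C(/COC(C)=O)C[C@H](O)/C=C(/CO)C[C@@H](OC(=O)CC(C)C)[C@H]1C(=C)CO | intermediate
26 | 14-oxo lactol (C12 epimers) | C=C1C(O)O[C@@H]2/C=C(/COC(C)=O)C[C@H](O)/C=C(/C=O)C[C@@H](OC(=O)CC(C)C)[C@@H]12 | intermediate
27 | CNP0524123.1 | C=C1C(=O)O[C@@H]2/C=C(/COC(C)=O)C[C@H](O)/C=C(/C=O)C[C@@H](OC(=O)CC(C)C)[C@@H]12 | target

## Step count
- Total steps: 14.
- Longest linear sequence: 12 (steps 1–8 and 11–14).

## Steps most likely to fail

**Step 7 (proposed new step).**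
- Risks: acylation of a silyl ether or of the 1,1-disubstituted alkene, or a rearrangement triggered by Et3SiOTf that leaves a silyl group on O8.
- Fallback with known chemistry, from 13 back to 16: treat 13 with TiCl4 in CH2Cl2 at −78 °C. This is the established Lewis-acid semipinacol rearrangement of 2,3-epoxy silyl ethers, with the same anti alkenyl shift, and it gives the β-hydroxy aldehyde (2R,3R,5E)-5-{[(tert-butyldimethylsilyl)oxy]methyl}-2-(3-[(tert-butyldimethylsilyl)oxy]prop-1-en-2-yl)-3-hydroxy-6-iodohex-5-enal F1.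
- Acylation of F1 with 14, pyridine and catalytic DMAP at −20 °C then gives 16.

**Step 11 (C2 control by the ligand).**
- Fallback from 18 and 22 back to 23: couple them with plain CrCl2/NiCl2 in DMSO to get the C2-epimeric alcohols F2.
- Oxidise only the more electron-rich, less hindered trisubstituted allylic alcohol with MnO2 to the C2 enone F3.
- Reduce F3 with (R)-Me-CBS and BH3·SMe2, with the alkenyl group acting as the large group, to the 2S alcohol 23.

**Step 12 (ten-membered ring with a trisubstituted alkene).**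
- Fallback from 18 back to 24. It fixes C4=C5 before ring closure and closes the ring at C1–C2.
- 2-Methylidene-4-[(triethylsilyl)oxy]butanal F4 is made from 4-[(triethylsilyl)oxy]butanal, 20 and pyrrolidinium propionate.
- Cross-metathesis of 18 with F4 (second-generation Hoveyda–Grubbs catalyst) gives the E enal F5, in which C15 is trans to C6; this is the thermodynamic enal geometry.
- NaBH4/CeCl3·7H2O gives the diol F6.
- Ac2O/2,4,6-collidine at −20 °C acetylates only the primary alcohol, giving the acetate F7.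
- PPTS/MeOH at 0 °C removes only the triethylsilyl group, giving the primary alcohol F8.
- TEMPO/PhI(OAc)2 gives the C2 aldehyde F9.
- Intramolecular Nozaki–Hiyama–Kishi reaction of F9 (CrCl2, NiCl2, the ligand of step 11, 1 mM) gives 24.

## Further compounds
F1 | step 7 | (7R,8R)-β-hydroxy aldehyde | O=C[C@H](C(=C)CO[Si](C)(C)C(C)(C)C)[C@H](O)C/C(CO[Si](C)(C)C(C)(C)C)=C\I
F2 | step 11 | C2-epimeric alcohols of 23 | C=C(COC(C)=O)CC(O)/C=C(/CO[Si](C)(C)C(C)(C)C)C[C@@H](OC(=O)CC(C)C)[C@@H](C(=C)CO[Si](C)(C)C(C)(C)C)[C@H](O)C=C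
F3 | step 11 | C2 enone | C=C(COC(C)=O)CC(=O)/C=C(/CO[Si](C)(C)C(C)(C)C)C[C@@H](OC(=O)CC(C)C)[C@@H](C(=C)CO[Si](C)(C)C(C)(C)C)[C@H](O)C=C
F4 | step 12 | 2-methylidene-4-[(triethylsilyl)oxy]butanal | C=C(C=O)CCO[Si](CC)(CC)CC
F5 | step 12 | C15 enal from cross-metathesis | O=C/C(CCO[Si](CC)(CC)CC)=C/[C@@H](O)[C@H](C(=C)CO[Si](C)(C)C(C)(C)C)[C@H](OC(=O)CC(C)C)C/C(CO[Si](C)(C)C(C)(C)C)=C\I
F6 | step 12 | C6,C15 diol | OC/C(CCO[Si](CC)(CC)CC)=C/[C@@H](O)[C@H](C(=C)CO[Si](C)(C)C(C)(C)C)[C@H](OC(=O)CC(C)C)C/C(CO[Si](C)(C)C(C)(C)C)=C\I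
F7 | step 12 | C15 acetate | CC(=O)OC/C(CCO[Si](CC)(CC)CC)=C/[C@@H](O)[C@H](C(=C)CO[Si](C)(C)C(C)(C)C)[C@H](OC(=O)CC(C)C)C/C(CO[Si](C)(C)C(C)(C)C)=C\I
F8 | step 12 | C2 primary alcohol | CC(=O)OC/C(CCO)=C/[C@@H](O)[C@H](C(=C)CO[Si](C)(C)C(C)(C)C)[C@H](OC(=O)CC(C)C)C/C(CO[Si](C)(C)C(C)(C)C)=C\I
F9 | step 12 | C2 aldehyde | CC(=O)OC/C(CC=O)=C/[C@@H](O)[C@H](C(=C)CO[Si](C)(C)C(C)(C)C)[C@H](OC(=O)CC(C)C)C/C(CO[Si](C)(C)C(C)(C)C)=C\I
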